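All constants stand for no real mixture; the flask was simulated.

Slowness of the start is what has to be reckoned in the spring flask, where living ends must form from initiator while free monomer is still coming out of the solid.

common to all: solid monomer 0.28 M; initiator 4.5 mM; time 6.0 min

| charge | temperature | remark |
|---|---|---|
| dawn | 70 °C |  |
| autumn |  | at 70 °C until 4.0 min, from then on at 30 °C |
| summer | 50 °C |  |
| spring | 30 °C |  |

    free monomer + initiator → living end + monomer in chains (k1 = 0.0747 M⁻¹ s⁻¹, Ea1 = 63.0 kJ mol⁻¹)
    free monomer + living end → monomer in chains + living end, rate k2*[living end]*[free monomer] (k2 = 1.29 M⁻¹ s⁻¹, Ea2 = 56.0 kJ mol⁻¹)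
    solid monomer ⇌ free monomer, rate k3*(cs3 - [free monomer]) while solid is left; crystals form when [free monomer] > cs3 (cs3 = 0.19 M, k3 = 0.00928 s⁻¹)
    monomer in chains ⇌ isomer of the product (K4 = 1.05, k4 = 0.00388 s⁻¹, Ea4 = 94.0 kJ mol⁻¹, ΔH4 = −70.0 kJ mol⁻¹)
    (constants at 50 °C)

- solid, in amounts per volume of the solution: solid monomer
- all constants are for 50 °C and move with temperature by the activation energies and enthalpies
- at the start none of the solid monomer is in solution

* the flask that comes out highest in amount of monomer in chains, in percent of the solid monomer charged, or "all alike" when all lie within 1.5 percentage points (dawn / autumn / summer / spring / all alike)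
* monomer in chains at the end, in percent of the solid monomer charged, dawn
* monomer in chains at the end, in percent of the solid monomer charged, autumn
* monomer in chains at the end, in percent of the solid monomer charged, summer
* monomer in chains at the end, in percent of the solid monomer charged, spring

Free monomer starts at nothing and cannot pass the solubility cs, while the charge stands higher, 0.28 M against 0.19 M. In spring, even the whole initiator charge as living ends would use free monomer at a rate constant of 0.0881 min⁻¹, slower than the dissolving coefficient k3. So in spring, as long as solid lasts, free monomer can be frozen near cs once a dissolving time θ = 1/k3 = 1.80 min has passed. With it frozen, initiator falls pseudo-first-order, and in spring τ = 1/(k1·cs) = 5.52 min, with k1 taken at the temperature of the flask, is the initiation time. Each living end then adds free monomer to chains at g = k2·cs, which in spring is 3.72 min⁻¹.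

A first ceiling for spring makes the whole initiator charge living ends at once and gives 37.5 % of the charge in chains. Letting τ run from the first moment, with free monomer already at cs, lowers the ceiling to 15.1 %. A floor counts nothing during two dissolving times and gives 3.30 %. My own figure delays the clock by one θ, which leaves 46.7 % of the initiator and puts 8.40 % in chains and isomer together. The isomer share should be slight in spring, because the relaxation half-life of 25.6 min is long against 6.0 min. Dawn stays to the end at 70 °C, hotter than summer and spring, while autumn leaves that temperature at 4.0 min. Growth at 70 °C runs 13.3 times as fast as at 30 °C, so I put dawn highest.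

The forecast names dawn and gives 79.5 %, 64 %, 39 % and 7.7 % for dawn, autumn, summer and spring, holding that “at 70 °C nearly everything is converted, at 50 °C a bit over half, and at 30 °C under a tenth”, and its spring value lies inside my bracket.

The simulation gives dawn highest, with 79.8 %, 65.9 %, 39.9 % and 7.89 % in the same order. Spring ends with 47 % of its initiator left, and its free monomer stands at 61.7 % of the charge against 67.9 % at solubility.

In spring at the end, free monomer is made 1.15 times as fast as it is used, and its half-life by growth, 15 min, is long against 6.0 min. That is the freeze, seen in the flask. In the neighbour at 15 °C, τ grows to 20.3 min and g falls to 1.17 min⁻¹, so the same delayed clock leaves 81.3 % of the initiator and puts 1.07 % in chains. The simulated neighbour has 81 % and 1.08 %.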